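**Retrosynthetic overview**
1. Numbering, also used in the names of the spiro compounds: ring A = C1(=CH2)–C2H2–C3H(OH)–C4H(Br)–C5Me2–C6(spiro); ring B = C6–C7H2–C8H2–C9(Me)(OH)–C10H(Cl)–C11H2. The target is 3R,4S,6S,9R,10S, with OH/Br cis on ring A and OH/Cl cis on ring B.
2. The plan rests on the homoallylic alcohol C1(=CH2)–C2H2–C3H(OH) of ring A, with bromine next to it at C4. This unit is what a type-two carbonyl-ene reaction leaves behind, so C2–C3 is cut back to a C3 aldehyde that already carries the 4S bromide and to an isopropenyl group on C6.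
3. Ring order: ring B is bought as a cyclohexanone monoketal and kept mirror-symmetric. Ring A is closed onto it in step 8. Ring B is desymmetrised only afterwards: C10–Cl and C6 by amine-catalysed chlorination, C9 by MeMgBr addition.
4. The C5–C6 bond between the two quaternary carbons comes from an Ireland–Claisen rearrangement of a prenyl ester. The acid carbon becomes C1 (MeLi, Wittig). The vinyl group becomes C4–C3 (hydroboration, oxidation, enamine-catalysed bromination).

Key step: step 8

Assumption: the (S)-diarylprolinol silyl ether of step 7 is taken to give the (S)-2-bromo aldehyde (open-face attack, as with other electrophiles), and an opposite sense would be met with the antipode. The imidazolidine enantiomer for step 10 is chosen by a calibration run to deliver the (S)-2-chloro ketone; both amines are accessible in both mirror-image forms.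

Step 1
Reactants: 1 ethyl 1,4-dioxaspiro[4.5]decane-8-carboxylate; 2 3-methylbut-2-en-1-ol (prenol)
Product: 3 3-methylbut-2-en-1-yl 1,4-dioxaspiro[4.5]decane-8-carboxylate
Conditions: 2 (4 equiv), Ti(OEt)4 (10 mol %), toluene, 110 °C, EtOH distilled off
Reagents that add atoms: none
Why: Titanate-catalysed transesterification runs under neutral conditions, so the dioxolane and the acid-sensitive allylic alcohol are untouched, and removal of ethanol drives the equilibrium to the prenyl ester.

Step 2
Reactants: 3 3-methylbut-2-en-1-yl 1,4-dioxaspiro[4.5]decane-8-carboxylate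
Product: 6 8-(2-methylbut-3-en-2-yl)-1,4-dioxaspiro[4.5]decane-8-carboxylic acid, via silyl ketene acetal 4 (not isolated), via trimethylsilyl ester 5 (not isolated)
Conditions: LiN(iPr)2, THF, −78 °C; Me3SiCl, −78 °C to rt, then reflux; aq citric acid (pH 4), 0 °C
Reagents that add atoms: chlorotrimethylsilane, C[Si](C)(C)Cl (its silyl group is carried by 4 and 5 only and is lost on work-up)
Why: Ireland–Claisen rearrangement: O-silylation of the ester enolate gives 4 (no E/Z issue, because the α-carbon lies on the mirror plane of ring B), and its irreversible [3,3]-shift joins C6 to the dimethyl-substituted alkene terminus, an established way to link two quaternary carbons, with no stereocentre formed.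

Step 3
Reactants: 6 8-(2-methylbut-3-en-2-yl)-1,4-dioxaspiro[4.5]decane-8-carboxylic acid
Product: 8 1-[8-(2-methylbut-3-en-2-yl)-1,4-dioxaspiro[4.5]decan-8-yl]ethan-1-one, via dilithium gem-diolate 7 (not isolated)
Conditions: MeLi (3.5 equiv), Et2O, 0 °C to rt; inverse quench into cold aq NH4Cl
Reagents that add atoms: methyllithium, [Li]C
Why: Addition of an alkyllithium to a lithium carboxylate stops at the stable gem-diolate 7, which collapses to the methyl ketone only on quench, so no tertiary alcohol should form, and MeLi is small enough to reach this neopentyl-type carboxylate.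

Step 4
Reactants: 8 1-[8-(2-methylbut-3-en-2-yl)-1,4-dioxaspiro[4.5]decan-8-yl]ethan-1-one; 9 methyltriphenylphosphonium bromide
Product: 11 8-(2-methylbut-3-en-2-yl)-8-(prop-1-en-2-yl)-1,4-dioxaspiro[4.5]decane, via methylenetriphenylphosphorane 10 (not isolated)
Conditions: 9 (4 equiv), KOtBu (4 equiv), toluene, rt then 100 °C
Reagents that add atoms: none
Why: Wittig methylenation with the ylide made by KOtBu in hot toluene is the standard answer to hindered, enolisable ketones, since enolisation is reversible there while oxaphosphetane collapse is not, and the ketal and vinyl group are inert.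

Step 5
Reactants: 11 8-(2-methylbut-3-en-2-yl)-8-(prop-1-en-2-yl)-1,4-dioxaspiro[4.5]decane
Product: 13 3-methyl-3-[8-(prop-1-en-2-yl)-1,4-dioxaspiro[4.5]decan-8-yl]butan-1-ol, via trialkylborane 12 (not isolated)
Conditions: (Me2CHCHMe)2BH (1.2 equiv, from BH3·THF and 2-methylbut-2-ene, 0 °C), THF, 0 °C; then NaOH, H2O2, 0 °C to rt
Reagents that add atoms: hydrogen peroxide, OO; disiamylborane, CC(C)C(C)BC(C)C(C)C (boron and its two alkyl groups are carried by 12 only)
Why: Hydroboration–oxidation with a bulky dialkylborane puts boron on the terminal carbon C3 and favours a monosubstituted over a 1,1-disubstituted alkene, and here the isopropenyl group is in addition bound to quaternary C6, so only the vinyl group should react.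

Step 6
Reactants: 13 3-methyl-3-[8-(prop-1-en-2-yl)-1,4-dioxaspiro[4.5]decan-8-yl]butan-1-ol
Product: 14 3-methyl-3-[8-(prop-1-en-2-yl)-1,4-dioxaspiro[4.5]decan-8-yl]butanal
Conditions: TEMPO (2,2,6,6-tetramethylpiperidin-1-oxyl, 10 mol %), PhI(OAc)2 (1.1 equiv), CH2Cl2, rt
Reagents that add atoms: none
Why: Oxoammonium-mediated oxidation of a primary alcohol stops at the aldehyde and leaves the alkene and the ketal alone.

Step 7
Reactants: 14 3-methyl-3-[8-(prop-1-en-2-yl)-1,4-dioxaspiro[4.5]decan-8-yl]butanal
Product: 15 (S)-2-bromo-3-methyl-3-[8-(prop-1-en-2-yl)-1,4-dioxaspiro[4.5]decan-8-yl]butanal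
Conditions: (S)-2-{bis[3,5-bis(trifluoromethyl)phenyl][(trimethylsilyl)oxy]methyl}pyrrolidine (20 mol %), PhCO2H (20 mol %), 4,4-dibromo-2,6-di-tert-butylcyclohexa-2,5-dien-1-one (1.05 equiv), CH2Cl2/pentane, −24 °C; cold filtration through silica
Reagents that add atoms: 4,4-dibromo-2,6-di-tert-butylcyclohexa-2,5-dien-1-one, O=C1C(C(C)(C)C)=CC(Br)(Br)C=C1C(C)(C)C
Why: Enamine-catalysed α-bromination of an aldehyde: the bulky diaryl(silyloxy)methyl group shields one face of the E-enamine, so the mild bromine donor attacks the open face and sets 4S, aldehydes with a tert-alkyl β-carbon are accepted by this catalysis, the enamine outruns the hindered isopropenyl group, and the product cannot lose HBr because C5 has no hydrogen.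

Step 8
Reactants: 15 (S)-2-bromo-3-methyl-3-[8-(prop-1-en-2-yl)-1,4-dioxaspiro[4.5]decan-8-yl]butanal
Product: 17 (3R,4S)-4-bromo-3-hydroxy-5,5-dimethyl-1-methylidenespiro[5.5]undecan-9-one ethylene ketal, via chloro(methyl)aluminium alkoxide 16 (not isolated)
Conditions: Me2AlCl (2.5 equiv), CH2Cl2, −78 to −30 °C; then aq potassium sodium tartrate
Reagents that add atoms: dimethylaluminium chloride, C[Al](C)Cl (aluminium, one methyl and chloride are carried by 16 only)
Why: Me2AlCl binds the C3 aldehyde oxygen, the CH2 terminus of the isopropenyl group on C6 attacks C3 (new bond C2–C3) while one hydrogen of the allylic methyl passes to oxygen through a six-atom array, so the former methyl becomes the exocyclic C1=CH2, and the alcohol–aluminium complex then loses methane to give 16, which removes the only acidic proton and spares ketal and alkene. The closest known reaction type is this very one, the Me2AlCl-promoted type-two intramolecular carbonyl-ene cyclisation of 5-methylhex-5-enals to 3-methylenecyclohexanols, whose accepted chair model places the oxygen pseudoaxial and a 2-substituent equatorial, and halogen-bearing aldehydes are known to be strong enophiles. Ring A closes as a six-membered carbocycle in the type-two mode: the tether sits on the central ene carbon C1, both alkene carbons (C1, C2) become ring members, the carbonyl is attacked 6-exo-trig with its oxygen outside the ring, and the array is chair-like and bicyclo[3.3.1]-shaped. The one new stereocentre, C3, is controlled by the resident 4S centre: Br takes the equatorial site (axial Br would meet the axial ring-B methylene on C6) and so lies antiperiplanar to the forming C2–C3 bond, as the polar Felkin–Anh model asks, while the aluminium-bound oxygen must be pseudoaxial to reach the methyl hydrogen, which gives the cis C3–OH/C4–Br pair, 3R. The step needs ene closure to win over methyl transfer from aluminium, enolisation at C4 and ketal opening, and it needs a single mode of hydrogen transfer: the adjacent quaternary carbons C5 and C6 press the reacting ends together, C6 has no hydrogen so the methyl is the sole donor, C5 has none so HBr cannot be lost, and low temperature with excess Lewis acid (the ketal oxygens tie up part of it) covers the rest. The price is a syn-axial contact between the aluminium-bound oxygen and the axial C5 methyl, which is why the risk of the route sits here.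

Step 9
Reactants: 17 (3R,4S)-4-bromo-3-hydroxy-5,5-dimethyl-1-methylidenespiro[5.5]undecan-9-one ethylene ketal
Product: 18 (3R,4S)-4-bromo-3-hydroxy-5,5-dimethyl-1-methylidenespiro[5.5]undecan-9-one
Conditions: 1 M aq HCl, THF, rt
Reagents that add atoms: water, O
Why: Acid-catalysed ketal hydrolysis is tolerated by the neopentyl-type secondary bromide, the cis-bromohydrin (no antiperiplanar O/Br pair) and the 1,1-disubstituted alkene in dilute acid at room temperature, and C3–OH needs no protection in the two steps that follow.

Step 10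
Reactants: 18 (3R,4S)-4-bromo-3-hydroxy-5,5-dimethyl-1-methylidenespiro[5.5]undecan-9-one
Product: 19 (3R,4S,6S,10S)-4-bromo-10-chloro-3-hydroxy-5,5-dimethyl-1-methylidenespiro[5.5]undecan-9-one
Conditions: N-chlorosuccinimide (1.3 equiv), trans-4,5-diphenylimidazolidine (20 mol %, one enantiomer, of the handedness that gives 19), 2-nitrobenzoic acid (50 mol %), MeCN, −24 °C
Reagents that add atoms: N-chlorosuccinimide, O=C1CCC(=O)N1Cl
Why: Enamine-catalysed α-chlorination of a cyclohexanone, used here as a desymmetrisation: the C2-symmetric amine fixes the new C–Cl carbon as S, and since ring B is expected to sit in the chair with bulky C5 equatorial and C1 axial, where an axial chlorine would be syn-axial to C1, an S-configured equatorial chloride is possible only at C10 and not at C8, which sets C6 as S in the same event.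

Step 11
Reactants: 19 (3R,4S,6S,10S)-4-bromo-10-chloro-3-hydroxy-5,5-dimethyl-1-methylidenespiro[5.5]undecan-9-one
Product: 21 (3R,4S,6S,9R,10S)-4-bromo-10-chloro-5,5,9-trimethyl-1-methylidenespiro[5.5]undecane-3,9-diol (CNP0121782.1), via bis(bromomagnesium) alkoxide 20 (not isolated)
Conditions: MeMgBr (3.5 equiv), THF/Et2O, −78 °C; aq NH4Cl at −78 °C
Reagents that add atoms: methylmagnesium bromide, C[Mg]Br
Why: Grignard addition to a 2-chlorocyclohexanone: with Cl locked equatorial the small methyl nucleophile should enter along the equatorial trajectory, trans to chlorine and clear of the axial hydrogens on C7 and C11, to give the axial C9–OH cis to Cl (9R, the classical cis-chlorohydrin outcome), while the first equivalent only deprotonates C3–OH and at −78 °C neither halide nor either cis-halohydrin alkoxide has an anti O/halogen arrangement to react further.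

**Compound list**
1 | ethyl 1,4-dioxaspiro[4.5]decane-8-carboxylate | CCOC(=O)C1CCC2(CC1)OCCO2 | starting material
2 | 3-methylbut-2-en-1-ol (prenol) | CC(C)=CCO | starting material
3 | 3-methylbut-2-en-1-yl 1,4-dioxaspiro[4.5]decane-8-carboxylate | CC(C)=CCOC(=O)C1CCC2(CC1)OCCO2 | intermediate
4 | [(1,4-dioxaspiro[4.5]decan-8-ylidene)(3-methylbut-2-en-1-yloxy)methoxy]trimethylsilane (silyl ketene acetal, not isolated) | CC(C)=CCOC(O[Si](C)(C)C)=C1CCC2(CC1)OCCO2 | intermediate
5 | trimethylsilyl 8-(2-methylbut-3-en-2-yl)-1,4-dioxaspiro[4.5]decane-8-carboxylate (not isolated) | C=CC(C)(C)C1(C(=O)O[Si](C)(C)C)CCC2(CC1)OCCO2 | intermediate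
6 | 8-(2-methylbut-3-en-2-yl)-1,4-dioxaspiro[4.5]decane-8-carboxylic acid | C=CC(C)(C)C1(C(=O)O)CCC2(CC1)OCCO2 | intermediate
7 | dilithium 1-[8-(2-methylbut-3-en-2-yl)-1,4-dioxaspiro[4.5]decan-8-yl]ethane-1,1-diolate (not isolated) | C=CC(C)(C)C1(C(C)([O-])[O-])CCC2(CC1)OCCO2.[Li+].[Li+] | intermediate
8 | 1-[8-(2-methylbut-3-en-2-yl)-1,4-dioxaspiro[4.5]decan-8-yl]ethan-1-one | C=CC(C)(C)C1(C(C)=O)CCC2(CC1)OCCO2 | intermediate
9 | methyltriphenylphosphonium bromide | C[P+](c1ccccc1)(c1ccccc1)c1ccccc1.[Br-] | starting material
10 | methylenetriphenylphosphorane (not isolated) | C=P(c1ccccc1)(c1ccccc1)c1ccccc1 | intermediate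
11 | 8-(2-methylbut-3-en-2-yl)-8-(prop-1-en-2-yl)-1,4-dioxaspiro[4.5]decane | C=CC(C)(C)C1(C(C)=C)CCC2(CC1)OCCO2 | intermediate
12 | bis(3-methylbutan-2-yl){3-methyl-3-[8-(prop-1-en-2-yl)-1,4-dioxaspiro[4.5]decan-8-yl]butyl}borane (not isolated) | C=C(C)C1(C(C)(C)CCB(C(C)C(C)C)C(C)C(C)C)CCC2(CC1)OCCO2 | intermediate
13 | 3-methyl-3-[8-(prop-1-en-2-yl)-1,4-dioxaspiro[4.5]decan-8-yl]butan-1-ol | C=C(C)C1(C(C)(C)CCO)CCC2(CC1)OCCO2 | intermediate
14 | 3-methyl-3-[8-(prop-1-en-2-yl)-1,4-dioxaspiro[4.5]decan-8-yl]butanal | C=C(C)C1(C(C)(C)CC=O)CCC2(CC1)OCCO2 | intermediate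
15 | (S)-2-bromo-3-methyl-3-[8-(prop-1-en-2-yl)-1,4-dioxaspiro[4.5]decan-8-yl]butanal | O=C[C@@H](Br)C(C)(C)C1(C(C)=C)CCC2(CC1)OCCO2 | intermediate
16 | chloro(methyl)aluminium C3-alkoxide of 17 (not isolated) | C=C1C[C@@H](O[Al](C)Cl)[C@@H](Br)C(C)(C)C12CCC3(CC2)OCCO3 | intermediate
17 | (3R,4S)-4-bromo-3-hydroxy-5,5-dimethyl-1-methylidenespiro[5.5]undecan-9-one ethylene ketal | C=C1C[C@@H](O)[C@@H](Br)C(C)(C)C12CCC3(CC2)OCCO3 | intermediate
18 | (3R,4S)-4-bromo-3-hydroxy-5,5-dimethyl-1-methylidenespiro[5.5]undecan-9-one | C=C1C[C@@H](O)[C@@H](Br)C(C)(C)C12CCC(=O)CC2 | intermediate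
19 | (3R,4S,6S,10S)-4-bromo-10-chloro-3-hydroxy-5,5-dimethyl-1-methylidenespiro[5.5]undecan-9-one | C=C1C[C@@H](O)[C@@H](Br)C(C)(C)[C@]12CCC(=O)[C@@H](Cl)C2 | intermediate
20 | C3,C9-bis(bromomagnesium) alkoxide of 21 (not isolated) | C=C1C[C@@H](O[Mg]Br)[C@@H](Br)C(C)(C)[C@]12CC[C@@](C)(O[Mg]Br)[C@@H](Cl)C2 | intermediate
21 | (3R,4S,6S,9R,10S)-4-bromo-10-chloro-5,5,9-trimethyl-1-methylidenespiro[5.5]undecane-3,9-diol (CNP0121782.1) | C=C1C[C@@H](O)[C@@H](Br)C(C)(C)[C@]12CC[C@@](C)(O)[C@@H](Cl)C2 | target

**Total step count:** 11. **Longest linear sequence:** 11 steps, from 1.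

**Steps most likely to fail**

First, step 8.
- What may go wrong: the syn-axial contact between the aluminium-bound oxygen and the axial C5 methyl may slow the chair-like closure. A boat-like or stepwise cationic path could then take over, and facial selectivity at C3 would be lost.
- Fallback: C3 is set by hydride delivery instead of by the ene array. The fallback sets out from 17 as obtained, whatever its composition at C3.
- Dess–Martin periodinane buffered with NaHCO3 (CH2Cl2, 0 °C) should give (4S)-4-bromo-5,5-dimethyl-1-methylidenespiro[5.5]undecane-3,9-dione 9-ethylene ketal F1, in which equatorial bromine remains the stable arrangement.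
- iBu2AlH (CH2Cl2, −78 °C) should then reach C3 along the equatorial trajectory, because the axial C5 methyl closes the axial one. This returns the axial 3R alcohol cis to bromine, and the route is rejoined at 17.

Second, step 10.
- What may go wrong: the amine catalyst may discriminate poorly between the diastereotopic C8 and C10 methylene groups, which is the choice that sets C6. This is most likely if the chair preference of ring B is weaker than assumed. Turnover may also be slow and invite over-chlorination.
- Fallback: group selection is handed to a chiral base, and the C10 configuration to thermodynamic control. The fallback sets out from 18.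
- LiN[(R)-CH(Me)Ph]2 (or its antipode, chosen by the same test as for the amine) is used with Me3SiCl present in THF at −90 °C. This is a selective deprotonation of a 4,4-disubstituted cyclohexanone with in situ quench, and it silylates C3–OH as well. It should give (3R,4S,6S)-4-bromo-5,5-dimethyl-1-methylidene-3,9-bis(trimethylsilyloxy)spiro[5.5]undec-9-ene F2.
- N-chlorosuccinimide in THF chlorinates C10 to give (3R,4S,6S,10S)-4-bromo-10-chloro-5,5-dimethyl-1-methylidene-3-(trimethylsilyloxy)spiro[5.5]undecan-9-one F3. A short exposure to Et3N lets the chloride settle in the equatorial position.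
- Citric acid in MeOH frees C3–OH, and the route is rejoined at 19.

Third, step 7.
- What may go wrong: enamine formation and iminium hydrolysis may be sluggish with so bulky a β-carbon. The bromide may also lose configurational purity by enamine or enol exchange during the long reaction or the filtration.
- Fallback: C4 is set by a covalently bound auxiliary. The fallback sets out from 14.
- Pinnick oxidation (NaClO2, NaH2PO4, 2-methylbut-2-ene, tBuOH/H2O) gives 3-methyl-3-[8-(prop-1-en-2-yl)-1,4-dioxaspiro[4.5]decan-8-yl]butanoic acid F4.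
- Dicyclohexylcarbodiimide, 4-(dimethylamino)pyridine and (S)-4-benzyloxazolidin-2-one give the N-acyl oxazolidinone F5.
- Bu2BOTf and iPr2NEt, then N-bromosuccinimide at −78 °C, brominate the Z-boron enolate on the face away from the benzyl group. This gives the (2S)-2-bromo N-acyl oxazolidinone F6.
- LiBH4 (Et2O with one equivalent of water, 0 °C) releases (S)-2-bromo-3-methyl-3-[8-(prop-1-en-2-yl)-1,4-dioxaspiro[4.5]decan-8-yl]butan-1-ol F7, whose neopentyl-type bromide resists epoxide closure.
- Dess–Martin periodinane oxidises F7 to the aldehyde, and the route is rejoined at 15.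

**Further compounds**
F1 | step 8 | (4S)-4-bromo-5,5-dimethyl-1-methylidenespiro[5.5]undecane-3,9-dione 9-ethylene ketal | C=C1CC(=O)[C@@H](Br)C(C)(C)C12CCC3(CC2)OCCO3
F2 | step 10 | (3R,4S,6S)-4-bromo-5,5-dimethyl-1-methylidene-3,9-bis(trimethylsilyloxy)spiro[5.5]undec-9-ene | C=C1C[C@@H](O[Si](C)(C)C)[C@@H](Br)C(C)(C)[C@]12CCC(O[Si](C)(C)C)=CC2
F3 | step 10 | (3R,4S,6S,10S)-4-bromo-10-chloro-5,5-dimethyl-1-methylidene-3-(trimethylsilyloxy)spiro[5.5]undecan-9-one | C=C1C[C@@H](O[Si](C)(C)C)[C@@H](Br)C(C)(C)[C@]12CCC(=O)[C@@H](Cl)C2
F4 | step 7 | 3-methyl-3-[8-(prop-1-en-2-yl)-1,4-dioxaspiro[4.5]decan-8-yl]butanoic acid | C=C(C)C1(CCC2(CC1)OCCO2)C(C)(C)CC(=O)O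
F5 | step 7 | (S)-4-benzyl-3-{3-methyl-3-[8-(prop-1-en-2-yl)-1,4-dioxaspiro[4.5]decan-8-yl]butanoyl}oxazolidin-2-one | C=C(C)C1(CCC2(CC1)OCCO2)C(C)(C)CC(=O)N1[C@@H](Cc2ccccc2)COC1=O
F6 | step 7 | (S)-4-benzyl-3-{(S)-2-bromo-3-methyl-3-[8-(prop-1-en-2-yl)-1,4-dioxaspiro[4.5]decan-8-yl]butanoyl}oxazolidin-2-one | C=C(C)C1(CCC2(CC1)OCCO2)C(C)(C)[C@H](Br)C(=O)N1[C@@H](Cc2ccccc2)COC1=O
F7 | step 7 | (S)-2-bromo-3-methyl-3-[8-(prop-1-en-2-yl)-1,4-dioxaspiro[4.5]decan-8-yl]butan-1-ol | C=C(C)C1(CCC2(CC1)OCCO2)C(C)(C)[C@H](Br)CO
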